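Remark on the chemistry: the target has no stereocentre and no stereogenic double bond, so no descriptor is needed; compounds 1 and 9 are taken as commercial.

## Structural features

1. The target is a depside. Ring A (acyl half: C1 carboxyl carbon, C2 OH, C3 CHO, C4 OH, C5 CH3, C6 CH3) and ring B (phenol half: C1 CO2CH3, C2 OCH3, C3 CH3, C4 O-acyl, C5 CH3, C6 CH3) are joined only through the ester C1(A)–C(=O)–O–C4(B).
2. Both benzene rings are hexasubstituted, and the molecule has no stereogenic element.
3. The ester bond is the crowded point: its acyl carbon sits between C2–OH and C6–CH3 of ring A, and its oxygen sits between the C3 and C5 methyl groups of ring B.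
4. The fragile groups are this aryl ester (an activated ester, open to alkoxides, hydroxide and amines), the aldehyde on C3 between two phenols, and the two free phenols of ring A, which would need protection in any carboxyl-activation chemistry.
5. Ring A carries oxygen on C2 and C4 and the carboxyl carbon on C1. This is the 1,3-alternation of a folded 3,5,7-trioxooctanoyl chain with one extra methyl group (on C5) and one extra carbon (the CHO on C3).
6. The key step exploits exactly this: the chain that becomes C(=O)–C1–C2(O)–C3–C4(O)–C5(CH3)–C6(CH3) of ring A is released as an acylketene, its sp carbon is captured by the O–H on C4 of ring B, and the ring is then closed between C1 and C6 by aldol condensation. The hindered ester and the hexasubstituted ring thus arise in one operation.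
7. The real difficulty is therefore the pair "ester bond plus ring A". Ring B is a pentasubstituted phenol reached from a commercial tetrasubstituted benzoate by functional-group chemistry.

## Logic of the disconnections

**20 to 18.** The C3–CHO bond of ring A is cut. In 18, C3 is the only hydrogen-bearing aromatic carbon of the whole molecule and lies between both hydroxyls, so an electrophilic formylation has a single possible site. The cut also keeps the aldehyde out of the enolate chemistry, the thermolysis and the hydrogenation. The gain is that 18 carries only phenols, esters and ethers. The demand is a formylation that works on a ring bearing an acyl group and leaves the aryl ester and the methyl ether of ring B intact.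

**18 to 8 and 14 (key disconnection).** Two bonds are cut: the acyl–oxygen bond of the depside and the C1–C6 bond of ring A. Ring A is opened to the chain of 16 (through 17), the chain is detached from the phenol oxygen as ketene 15, and 15 is masked as 14. The reason is that the crowded ester bond is then formed at a linear ketene carbon, before ring A and its ortho substituents exist, and the substitution pattern of ring A is written into the chain. The gain is large: a hexasubstituted aryl benzoate goes back to a phenol and a C12 dioxinone with no protecting group on ring A. The demand is that capture of 15 by the hindered O–H of 8 outruns internal capture, and that the aldol closure of 16 outruns loss of the aryloxide.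

**14 to 11.** The C3'–C4' bond of the side chain is cut (the bond between the methyl-bearing carbon and the terminal acetyl group). This makes the future C5 methyl of ring A the end of an ethyl ketone and brings in C6 with its methyl as an acetyl donor. The gain is one C–C bond back to a simple keto-dioxinone. The demand is reaction at the terminal carbanion of dianion 12 only, without proton transfer from the product.

**11 to 9.** The C1'–C2' bond is cut, which is a gamma-acylation of dienolate 10 by a propanoyl donor. The gain is a commercial starting material. The demand is C-acylation at the exocyclic carbon of 10 and tolerance of the acidic product.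

**8 to 5.** Two functional-group changes are taken back together: the C5 methyl of ring B to a formyl group and the free O4–H to a benzyl ether. One hydrogenation performs both (through 6 and 7), so the protecting-group removal costs no step. The demand is complete hydrogenolysis of the benzylic C–O bonds without touching the ester or the ring.

**5 to 3.** The C5–CHO bond of ring B is cut. C5 is the only free ring position of 3, para to OCH3 and ortho to the benzyloxy group, so regiochemistry is not in question (4 is the hydrolysable intermediate). The demand is a Lewis acid mild enough for the benzyl ether.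

**3 to 2 to 1.** The O2–CH3 and O4–CH2Ph bonds are cut. In 1 the O2–H is chelated to the ester and reacts last, so O4 is first blocked with a group that step 4 removes anyway, and O2 is then methylated. The gain is a commercial benzoate that already carries five of the six substituents of ring B. The demand is clean mono-alkylation in the first step.

## Other disconnections considered

**Alternative 1:** Only the acyl–oxygen bond of the depside is cut; this is the first disconnection that comes to mind. Forward, 8 would be acylated with the protected acid A1 (2,4-bis(benzyloxy)-3-formyl-5,6-dimethylbenzoic acid), activated as its acid chloride or mixed trifluoroacetic anhydride, to give the protected depside A2, followed by debenzylation. The chosen plan is preferred for three reasons.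
- The bond would have to form by addition of an oxygen flanked by two methyl groups to a benzoyl carbon flanked by OCH2Ph and CH3. The tetrahedral intermediate is strongly congested.
- A1 needs its own sequence of formylation, double protection and hydrolysis of a di-ortho-substituted ester.
- The final hydrogenolysis of A2 would have to spare an aryl aldehyde.

The chosen plan makes the same bond at an unhindered sp carbon and needs no protecting group on ring A.

**Alternative 2:** The C1–C2 and C5–C6 bonds of ring A are cut. Forward, a Diels–Alder reaction of the aryl ynoate A3 (the but-2-ynoate of 8) with diene A4 ((3Z)-1-methoxy-1,3-bis(trimethylsilyloxy)penta-1,3-diene), followed by loss of methanol and desilylation, would give 18 directly. The regiochemistry is right, because the ketene acetal terminus bonds to the alpha-carbon of the ynoate. The chosen plan is preferred for three reasons.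
- The new C5–C6 bond must join a methyl-bearing diene terminus to the methyl-bearing beta-carbon of a beta-alkyl ynoate. That is a slow bimolecular pairing that calls for high temperature.
- At such temperature a silyl ketene acetal is prone to silyl transfer and to Claisen-type attack on the aryl ester of A3.
- The ester must first be made in a separate acylation, and the route is one step longer.

The ring closure of the chosen plan is intramolecular and forms no C–C bond between two hindered carbons in a bimolecular step.

**Alternative 3:** The aryl–oxygen bond between the ester oxygen and C4 of ring B is cut. Forward, a Cu(OAc)2-mediated Chan–Lam coupling of acid A1 with the boronic acid A5 ([3-methoxy-4-(methoxycarbonyl)-2,5,6-trimethylphenyl]boronic acid) would give A2, again followed by debenzylation. The chosen plan is preferred for three reasons.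
- The boron of A5 sits between two methyl groups, so transmetalation should be slow and protodeboronation should compete.
- A carboxylate is among the weakest partners for C–O coupling.
- A1 and its protecting groups are still required, and A5 needs halogenation and borylation of a pentasubstituted arene.

No problem of Alternative 1 is removed, and steps are added.

Key step: step 7

## Route

Step 1
Reactants: 1 methyl 2,4-dihydroxy-3,6-dimethylbenzoate
Product: 2 methyl 4-(benzyloxy)-2-hydroxy-3,6-dimethylbenzoate
Conditions: BnBr (1.05 equiv), K2CO3 (1.1 equiv), acetone, reflux
Reagents that add atoms: benzyl bromide, BrCc1ccccc1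
Why: Williamson ether synthesis; the O2–H of 1 is locked in a hydrogen bond to the ester carbonyl and is the weaker acid, so carbonate ionizes and benzylates the O4–H selectively, as is general for 2,4-dihydroxybenzoates.

Step 2
Reactants: 2 methyl 4-(benzyloxy)-2-hydroxy-3,6-dimethylbenzoate
Product: 3 methyl 4-(benzyloxy)-2-methoxy-3,6-dimethylbenzoate
Conditions: MeI (3 equiv), K2CO3 (2 equiv), DMF, 60 °C
Reagents that add atoms: iodomethane, CI
Why: Williamson ether synthesis on the remaining chelated phenol, which needs the polar solvent, heat and an excess of the small electrophile; the methyl ester and the benzyl ether are inert to these conditions.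

Step 3
Reactants: 3 methyl 4-(benzyloxy)-2-methoxy-3,6-dimethylbenzoate
Product: 5 methyl 4-(benzyloxy)-5-formyl-2-methoxy-3,6-dimethylbenzoate, via α-chloro ether 4 (not isolated)
Conditions: Cl2CHOMe (1.5 equiv), SnCl4 (1.5 equiv), CH2Cl2, −20 → 0 °C; then ice-cold 1 M HCl
Reagents that add atoms: dichloromethyl methyl ether, COC(Cl)Cl; water, O
Why: Rieche formylation; C5 is the only hydrogen-bearing carbon of the benzoate ring and is para to OCH3 and ortho to the benzyloxy group, so the chloro(methoxy)carbenium electrophile can attack only there, and aqueous acid hydrolyses 4 to the aldehyde. SnCl4 at low temperature is chosen to spare the benzyl ether; loss of the benzyl group after formylation would do no harm, because step 4 removes it in any case.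

Step 4
Reactants: 5 methyl 4-(benzyloxy)-5-formyl-2-methoxy-3,6-dimethylbenzoate
Product: 8 methyl 4-hydroxy-2-methoxy-3,5,6-trimethylbenzoate, via debenzylated aldehyde 6 (not isolated), via hydroxymethyl phenol 7 (not isolated)
Conditions: H2 (3 atm), 10% Pd/C, EtOAc–AcOH 4:1, HCl (cat.), rt → 40 °C
Reagents that add atoms: none
Why: Catalytic hydrogenolysis does two jobs: the benzyl ether is cleaved to 6, the aldehyde of 6 is hydrogenated to the ortho-hydroxybenzyl alcohol 7, and the acid-activated benzylic C–O bond of 7 is hydrogenolysed to the methyl group. The ester, the methyl ether and the arene should not be reduced under these conditions.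

Step 5
Reactants: 9 2,2,6-trimethyl-4H-1,3-dioxin-4-one
Product: 11 2,2-dimethyl-6-(2-oxobutyl)-4H-1,3-dioxin-4-one, via lithium dienolate 10 (not isolated)
Conditions: 9 (2.0 equiv), LiN(SiMe3)2 (2.0 equiv), THF, −78 °C; EtCOCl (1.0 equiv), −78 °C; then 1 M HCl
Reagents that add atoms: propanoyl chloride, CCC(Cl)=O
Why: Vinylogous Claisen acylation; the amide base removes a proton from the C6 methyl group of 9 and the cross-conjugated dienolate 10 is acylated at its exocyclic carbon by the acid chloride. Twofold 10 is used because the product is more acidic than 9 and consumes one equivalent of enolate.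

Step 6
Reactants: 11 2,2-dimethyl-6-(2-oxobutyl)-4H-1,3-dioxin-4-one
Product: 14 2,2-dimethyl-6-(3-methyl-2,4-dioxopentyl)-4H-1,3-dioxin-4-one, via dilithium dianion 12 (not isolated), via tetrahedral adduct 13 (not isolated)
Conditions: LiN(iPr)2 (LDA, 2.2 equiv), THF, −78 → −40 °C; MeC(O)N(OMe)Me (1.2 equiv), −78 → −20 °C; then 1 M HCl, 0 °C
Reagents that add atoms: N-methoxy-N-methylacetamide, CC(=O)N(C)OC
Why: Claisen-type acylation of a 1,3-dicarbonyl dianion at its terminal carbon; the base removes first the doubly activated C1' proton and then a C3' proton, and the last-formed, most basic carbanion of 12 adds to the N-methoxy-N-methyl amide. The chelated adduct 13 should hold until the acidic quench, so that the acidic product never meets unreacted 12; 14 is racemic, largely enolized and is used without chromatography on silica because it aromatizes easily.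

Step 7
Reactants: 8 methyl 4-hydroxy-2-methoxy-3,5,6-trimethylbenzoate; 14 2,2-dimethyl-6-(3-methyl-2,4-dioxopentyl)-4H-1,3-dioxin-4-one
Product: 18 methyl 4-[(2,4-dihydroxy-5,6-dimethylbenzoyl)oxy]-2-methoxy-3,5,6-trimethylbenzoate, via acylketene 15 (not isolated), via aryl triketo ester 16 (not isolated), via aldol adduct 17 (not isolated)
Conditions: 8 (1.0 equiv, 0.5 M), 14 (1.5 equiv, added over 1 h), PhMe, 110 °C; then rt, Et3N (2 equiv); then TFA (5 equiv), rt
Reagents that add atoms: none
Why: At 110 °C 14 should undergo a retro-hetero-Diels–Alder reaction with loss of acetone to give acylketene 15. The O–H of 8 adds to 15 through a planar six-centre transition state in which the acyl oxygen takes the proton; the electrophile is an sp carbon with no ortho substituents yet, so the two methyl groups flanking the oxygen of 8 cost little, and the aryl ester 16 is in place before ring A exists. Et3N then forms the enolate at C2 of the chain of 16 (between ester and ketone), which attacks the C7 methyl ketone in a 6-(enolendo)-exo-trig aldol closure to 17, and TFA dehydrates 17, after which enolization of the two remaining ketones gives the aromatic ring A of 18. The closest known reaction type is the thermolysis of keto-dioxinones in the presence of alcohols, which gives resorcylate esters by ketene capture and aldol aromatization, together with the thermal acetoacetylation of phenols by 9. No stereocentre remains, since the centres of 14, 16 and 17 are erased on aromatization. The first selectivity needed is capture of 15 by 8 faster than capture by the enol oxygen of its own chain, which a concentrated solution of 8 and slow addition of 14 should favour. The second is aldol attack of C2 on C7 faster than attack of C6 or of the C5 enol oxygen on the aryl ester with loss of the aryloxide; this is supported by the methyl group on C6 (a tertiary, poor nucleophile whose Claisen product could not aromatize), by the mild amine base in the absence of any alcohol, and by the irreversible aromatization that drains 17. The position of every substituent of ring A follows from the chain, so no regioisomer can arise.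

Step 8
Reactants: 18 methyl 4-[(2,4-dihydroxy-5,6-dimethylbenzoyl)oxy]-2-methoxy-3,5,6-trimethylbenzoate
Product: 20 methyl 4-[(3-formyl-2,4-dihydroxy-5,6-dimethylbenzoyl)oxy]-2-methoxy-3,5,6-trimethylbenzoate (the target), via α-chloro ether 19 (not isolated)
Conditions: Cl2CHOMe (3 equiv), TiCl4 (4 equiv), CH2Cl2, −20 → 0 °C; then 1 M HCl, rt
Reagents that add atoms: dichloromethyl methyl ether, COC(Cl)Cl; water, O
Why: Rieche formylation directed by titanium phenoxides; C3 of ring A is the only aromatic C–H in 18 and is ortho to both hydroxyls, so the chelated electrophile is delivered there and aqueous acid hydrolyses 19 to the aldehyde. Ring B has no free position, and the hindered aryl ester should survive the Lewis acid at 0 °C.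

## Compound list

1 | methyl 2,4-dihydroxy-3,6-dimethylbenzoate | COC(=O)c1c(C)cc(O)c(C)c1O | starting material
2 | methyl 4-(benzyloxy)-2-hydroxy-3,6-dimethylbenzoate | COC(=O)c1c(C)cc(OCc2ccccc2)c(C)c1O | intermediate
3 | methyl 4-(benzyloxy)-2-methoxy-3,6-dimethylbenzoate | COC(=O)c1c(C)cc(OCc2ccccc2)c(C)c1OC | intermediate
4 | methyl 4-(benzyloxy)-5-[chloro(methoxy)methyl]-2-methoxy-3,6-dimethylbenzoate (formed in the flask, not isolated) | COC(=O)c1c(C)c(C(Cl)OC)c(OCc2ccccc2)c(C)c1OC | intermediate
5 | methyl 4-(benzyloxy)-5-formyl-2-methoxy-3,6-dimethylbenzoate | COC(=O)c1c(C)c(C=O)c(OCc2ccccc2)c(C)c1OC | intermediate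
6 | methyl 5-formyl-4-hydroxy-2-methoxy-3,6-dimethylbenzoate (formed in the flask, not isolated) | COC(=O)c1c(C)c(C=O)c(O)c(C)c1OC | intermediate
7 | methyl 4-hydroxy-5-(hydroxymethyl)-2-methoxy-3,6-dimethylbenzoate (formed in the flask, not isolated) | COC(=O)c1c(C)c(CO)c(O)c(C)c1OC | intermediate
8 | methyl 4-hydroxy-2-methoxy-3,5,6-trimethylbenzoate | COC(=O)c1c(C)c(C)c(O)c(C)c1OC | intermediate
9 | 2,2,6-trimethyl-4H-1,3-dioxin-4-one | CC1=CC(=O)OC(C)(C)O1 | starting material
10 | lithium 2,2-dimethyl-6-methylidene-6H-1,3-dioxin-4-olate, the dienolate of 9 (formed in the flask, not isolated) | C=C1C=C([O-])OC(C)(C)O1.[Li+] | intermediate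
11 | 2,2-dimethyl-6-(2-oxobutyl)-4H-1,3-dioxin-4-one | CCC(=O)CC1=CC(=O)OC(C)(C)O1 | intermediate
12 | dilithium dienolate of 11, deprotonated at C1' and C3' of the oxobutyl chain (formed in the flask, not isolated) | CC=C([O-])C=C1C=C([O-])OC(C)(C)O1.[Li+].[Li+] | intermediate
13 | dilithium salt of the adduct of 12 with N-methoxy-N-methylacetamide, C3' bearing a C(O−)(CH3)N(OCH3)CH3 group (mixture of stereoisomers; formed in the flask, not isolated) | CON(C)C(C)([O-])C(C)C(=O)C=C1C=C([O-])OC(C)(C)O1.[Li+].[Li+] | intermediate
14 | 2,2-dimethyl-6-(3-methyl-2,4-dioxopentyl)-4H-1,3-dioxin-4-one (racemic, enolizable) | CC(=O)C(C)C(=O)CC1=CC(=O)OC(C)(C)O1 | intermediate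
15 | 6-methyloct-1-ene-1,3,5,7-tetrone, the acylketene (racemic; formed in the flask, not isolated) | CC(=O)C(C)C(=O)CC(=O)C=C=O | intermediate
16 | methyl 2-methoxy-3,5,6-trimethyl-4-[(6-methyl-3,5,7-trioxooctanoyl)oxy]benzoate (racemic; formed in the flask, not isolated) | CC(=O)C(C)C(=O)CC(=O)CC(=O)Oc1c(C)c(C)c(C(=O)OC)c(OC)c1C | intermediate
17 | methyl 4-{[(2-hydroxy-2,3-dimethyl-4,6-dioxocyclohexyl)carbonyl]oxy}-2-methoxy-3,5,6-trimethylbenzoate (mixture of stereoisomers; formed in the flask, not isolated) | COC(=O)c1c(C)c(C)c(OC(=O)C2C(=O)CC(=O)C(C)C2(C)O)c(C)c1OC | intermediate
18 | methyl 4-[(2,4-dihydroxy-5,6-dimethylbenzoyl)oxy]-2-methoxy-3,5,6-trimethylbenzoate | COC(=O)c1c(C)c(C)c(OC(=O)c2c(C)c(C)c(O)cc2O)c(C)c1OC | intermediate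
19 | methyl 4-({3-[chloro(methoxy)methyl]-2,4-dihydroxy-5,6-dimethylbenzoyl}oxy)-2-methoxy-3,5,6-trimethylbenzoate (formed in the flask, not isolated) | COC(=O)c1c(C)c(C)c(OC(=O)c2c(C)c(C)c(O)c(C(Cl)OC)c2O)c(C)c1OC | intermediate
20 | methyl 4-[(3-formyl-2,4-dihydroxy-5,6-dimethylbenzoyl)oxy]-2-methoxy-3,5,6-trimethylbenzoate | COC(=O)c1c(C)c(C)c(OC(=O)c2c(C)c(C)c(O)c(C=O)c2O)c(C)c1OC | target

## Step count and least certain steps

Total step count: 8. Longest linear sequence: 6 steps (steps 1, 2, 3, 4, 7 and 8, from 1). The branch from 9 (steps 5 and 6) joins at step 7.

**Step 7 (key step).** Two processes are most likely to go wrong.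
- Capture of the ketene by the enol oxygen of its own chain is unimolecular. It competes with capture by a phenol whose oxygen is flanked by two methyl groups and is made less nucleophilic by the para ester.
- After capture, amine-induced expulsion of the good aryloxide leaving group (by lactonization or by reversion to the ketene) competes with the aldol closure.

The fallback sets out from 14 and comes back at 18. Compound 14 is aromatized on its own with Et3N in CH2Cl2, by aldol condensation of the dioxinone C5 onto the terminal ketone, to 7-hydroxy-2,2,5,6-tetramethyl-4H-1,3-benzodioxin-4-one F1. Its phenol is silylated (TBSCl, imidazole, DMF) to 7-[(tert-butyldimethylsilyl)oxy]-2,2,5,6-tetramethyl-4H-1,3-benzodioxin-4-one F2. Irradiation of F2 at 300 nm in CH2Cl2 in the presence of 8 transfers the acyl group to the phenol oxygen with loss of acetone (photochemical acylation by a benzodioxinone) and gives the silylated depside methyl 4-({4-[(tert-butyldimethylsilyl)oxy]-2-hydroxy-5,6-dimethylbenzoyl}oxy)-2-methoxy-3,5,6-trimethylbenzoate F3. HF·pyridine in THF removes the silyl group to give 18. Here the aromatic ring is made before the ester, so the ketene capture no longer has to compete with an enolizable chain.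

**Step 6.** Proton transfer to the strongly basic dianion, from the acetyl group of the amide or from adventitious product, and incomplete second deprotonation would return 11 and lower conversion. The fallback sets out from 11 and comes back at 14. Dianion 12 is added to acetaldehyde at −78 °C, an aldol addition that is faster than any proton transfer, to give 6-(4-hydroxy-3-methyl-2-oxopentyl)-2,2-dimethyl-4H-1,3-dioxin-4-one F4 as a mixture of diastereomers. The secondary alcohol of F4 is then oxidized with 2-iodoxybenzoic acid in EtOAc at reflux to 14.

**Step 8.** Substitution at C3 may be sluggish, because the position lies between two chelated oxygens on a ring that bears an acyl group. Prolonged exposure to TiCl4 could then cleave the aryl ester or the methyl ether next to the ester of ring B. The fallback sets out from 18 and comes back at 20. Compound 18 is heated with phenylboronic acid and paraformaldehyde (propanoic acid cat., PhMe, reflux, azeotropic removal of water); the C–C bond forms inside a phenoxyboronate–formaldehyde complex and is therefore ortho-specific, giving the cyclic boronate methyl 4-{[(5-hydroxy-7,8-dimethyl-2-phenyl-4H-1,3,2-benzodioxaborin-6-yl)carbonyl]oxy}-2-methoxy-3,5,6-trimethylbenzoate F5. Exchange with propane-1,3-diol releases methyl 4-{[2,4-dihydroxy-3-(hydroxymethyl)-5,6-dimethylbenzoyl]oxy}-2-methoxy-3,5,6-trimethylbenzoate F6. MnO2 in CH2Cl2 then oxidizes the benzylic alcohol of F6 to the aldehyde 20.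

**Step 3.** The Lewis acid may remove the benzyl group before formylation, and the benzyl cation may then re-attach at C5, the only free ring position. The fallback sets out from 3 and comes back at 6. Compound 3 is hydrogenolysed (H2, Pd/C, EtOAc) to methyl 4-hydroxy-2-methoxy-3,6-dimethylbenzoate F7. F7 is formylated at its only free ortho position with MgCl2, Et3N and paraformaldehyde in MeCN at reflux, by magnesium-phenoxide-directed ortho-formylation, to give 6, here isolated. Compound 6 is then hydrogenated under the conditions of step 4 to 8.

## Further compounds

F1 | step 7 | 7-hydroxy-2,2,5,6-tetramethyl-4H-1,3-benzodioxin-4-one | CC1(C)OC(=O)c2c(C)c(C)c(O)cc2O1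
F2 | step 7 | 7-[(tert-butyldimethylsilyl)oxy]-2,2,5,6-tetramethyl-4H-1,3-benzodioxin-4-one | CC1(C)OC(=O)c2c(C)c(C)c(O[Si](C)(C)C(C)(C)C)cc2O1
F3 | step 7 | methyl 4-({4-[(tert-butyldimethylsilyl)oxy]-2-hydroxy-5,6-dimethylbenzoyl}oxy)-2-methoxy-3,5,6-trimethylbenzoate | COC(=O)c1c(C)c(C)c(OC(=O)c2c(C)c(C)c(O[Si](C)(C)C(C)(C)C)cc2O)c(C)c1OC
F4 | step 6 | 6-(4-hydroxy-3-methyl-2-oxopentyl)-2,2-dimethyl-4H-1,3-dioxin-4-one (mixture of diastereomers) | CC(O)C(C)C(=O)CC1=CC(=O)OC(C)(C)O1
F5 | step 8 | methyl 4-{[(5-hydroxy-7,8-dimethyl-2-phenyl-4H-1,3,2-benzodioxaborin-6-yl)carbonyl]oxy}-2-methoxy-3,5,6-trimethylbenzoate | COC(=O)c1c(C)c(C)c(OC(=O)c2c(C)c(C)c3OB(c4ccccc4)OCc3c2O)c(C)c1OC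
F6 | step 8 | methyl 4-{[2,4-dihydroxy-3-(hydroxymethyl)-5,6-dimethylbenzoyl]oxy}-2-methoxy-3,5,6-trimethylbenzoate | COC(=O)c1c(C)c(C)c(OC(=O)c2c(C)c(C)c(O)c(CO)c2O)c(C)c1OC
F7 | step 3 | methyl 4-hydroxy-2-methoxy-3,6-dimethylbenzoate | COC(=O)c1c(C)cc(O)c(C)c1OC
A1 | alternative 1 | 2,4-bis(benzyloxy)-3-formyl-5,6-dimethylbenzoic acid | O=Cc1c(OCc2ccccc2)c(C)c(C)c(C(=O)O)c1OCc1ccccc1
A2 | alternative 1 | methyl 4-{[2,4-bis(benzyloxy)-3-formyl-5,6-dimethylbenzoyl]oxy}-2-methoxy-3,5,6-trimethylbenzoate | COC(=O)c1c(C)c(C)c(OC(=O)c2c(C)c(C)c(OCc3ccccc3)c(C=O)c2OCc4ccccc4)c(C)c1OC
A3 | alternative 2 | methyl 4-(but-2-ynoyloxy)-2-methoxy-3,5,6-trimethylbenzoate | COC(=O)c1c(C)c(C)c(OC(=O)C#CC)c(C)c1OC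
A4 | alternative 2 | (3Z)-1-methoxy-1,3-bis(trimethylsilyloxy)penta-1,3-diene | C/C=C(\O[Si](C)(C)C)C=C(OC)O[Si](C)(C)C
A5 | alternative 3 | [3-methoxy-4-(methoxycarbonyl)-2,5,6-trimethylphenyl]boronic acid | COC(=O)c1c(C)c(C)c(B(O)O)c(C)c1OC
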